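**Retrosynthetic overview**
Numbering used throughout: ring A (five-membered) = C2, C3(=CH2), C4(OH), C5, C6; ring B (seven-membered) = C1(OH), C2, C6, C7(=CH2), C8(OH), C9, C10; side chain = C11(CH3), C12(OAc), C13, C14=C15(CH3)2.
Enabling feature: carbinol carbon C1 and ring-fusion carbon C2 are a latent enol ether. C6 is allylic to the exocyclic C7 methylene (latent allylsilane, three atoms from C2) and C10 is β to the oxygenated C12 (latent enoate), so rings A and B are a 5-exo and a 7-exo closure of one open chain C1–C12.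
Key disconnection: C2–C6 and C1–C10 together, back to an acyclic silyl dienol ether/allylsilane/enoate with two stereocentres. Forward, a redox-neutral photoinduced-electron-transfer bicyclisation joins donor to donor (C2/C6), then acceptor to acceptor (C1/C10); ring A forms first, ring B second.
The acyclic precursor comes from a C5 enal acetal by two rounds of Brown allylboration (C4, C8) and cross metathesis.
After the key step: ester to aldehyde, third allylboration (C12), acetate, prenyl end by cross metathesis, global desilylation.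

Key step: step 10

Assumption: the C5 enal acetal, 2-[(trimethylsilyl)methyl]prop-2-en-1-ol and both antipodes of B-allyldiisopinocampheylborane are taken as purchasable.

**Step 1**
Reactants: 1 (E)-4,4-dimethoxy-2-methylbut-2-enal
Product: 2 (2E,4R)-1,1-dimethoxy-3-methylhepta-2,6-dien-4-ol
Conditions: (+)-Ipc2B(allyl) (reagent derived from (−)-α-pinene), Et2O, −78 °C; then NaOH, H2O2, 0 °C to rt
Reagents that add atoms: (+)-B-allyldiisopinocampheylborane, C=CCB([C@H]1C[C@H]2C[C@@H]([C@@H]1C)C2(C)C)[C@H]1C[C@H]2C[C@@H]([C@@H]1C)C2(C)C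
Why: Brown asymmetric allylboration adds allyl 1,2 to the enal through a closed chair transition state and sets C4 as R under reagent control, while the basic work-up leaves the acetal intact.

**Step 2**
Reactants: 2 (2E,4R)-1,1-dimethoxy-3-methylhepta-2,6-dien-4-ol
Product: 3 TBS ether of 2, tert-butyl{[(2E,4R)-1,1-dimethoxy-3-methylhepta-2,6-dien-4-yl]oxy}dimethylsilane
Conditions: TBSCl, imidazole, DMF, rt
Reagents that add atoms: tert-butyldimethylsilyl chloride, CC(C)(C)[Si](C)(C)Cl
Why: Standard silyl ether formation on a secondary allylic alcohol under mildly basic conditions that do not touch the acetal or C4.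

**Step 3**
Reactants: 4 2-[(trimethylsilyl)methyl]prop-2-en-1-ol
Product: 5 2-[(trimethylsilyl)methyl]prop-2-enal
Conditions: MnO2, CH2Cl2, rt
Reagents that add atoms: none
Why: MnO2 oxidation of a primary allylic alcohol is neutral and selective, so the allylsilane is kept.

**Step 4**
Reactants: 3 TBS ether of 2; 5 2-[(trimethylsilyl)methyl]prop-2-enal
Product: 6 (2Z,5R,6E)-5-(tert-butyldimethylsilyloxy)-8,8-dimethoxy-6-methyl-2-[(trimethylsilyl)methyl]octa-2,6-dienal (chain trans to CHO)
Conditions: 5 (3 equiv), second-generation Hoveyda–Grubbs catalyst (5 mol %), CH2Cl2, 40 °C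
Reagents that add atoms: none
Why: Olefin cross metathesis of a terminal alkene with a 2-substituted acrolein (methacrolein-type partner) should form C6=C7 with the chain trans to the formyl group under thermodynamic control, the trisubstituted C2=C3 alkene being inert.

**Step 5**
Reactants: 6 (2Z,5R,6E)-dienal
Product: 7 (4S,5Z,8R,9E)-8-(tert-butyldimethylsilyloxy)-11,11-dimethoxy-9-methyl-5-[(trimethylsilyl)methyl]undeca-1,5,9-trien-4-ol
Conditions: (−)-Ipc2B(allyl) (reagent derived from (+)-α-pinene), Et2O, −78 °C; then NaOH, H2O2, 0 °C to rt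
Reagents that add atoms: (−)-B-allyldiisopinocampheylborane, C=CCB([C@@H]1C[C@@H]2C[C@H]([C@H]1C)C2(C)C)[C@@H]1C[C@@H]2C[C@H]([C@H]1C)C2(C)C
Why: Brown asymmetric allylboration of the α-branched enal sets C8 as S under reagent control and brings in C9 and C10.

**Step 6**
Reactants: 7 trienol
Product: 8 bis-TBS ether, (4S,5Z,8R,9E)-4,8-bis(tert-butyldimethylsilyloxy)-11,11-dimethoxy-9-methyl-5-[(trimethylsilyl)methyl]undeca-1,5,9-triene
Conditions: TBSCl, imidazole, DMAP (cat.), DMF, 40 °C
Reagents that add atoms: tert-butyldimethylsilyl chloride, CC(C)(C)[Si](C)(C)Cl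
Why: Silyl ether formation under non-acidic conditions protects C8–OH without harming the acetal or the allylsilane.

**Step 7**
Reactants: 8 bis-TBS ether
Product: 9 methyl (2E,5S,6Z,9R,10E)-5,9-bis(tert-butyldimethylsilyloxy)-12,12-dimethoxy-2,10-dimethyl-6-[(trimethylsilyl)methyl]dodeca-2,6,10-trienoate
Conditions: methyl methacrylate (10 equiv), second-generation Hoveyda–Grubbs catalyst (10 mol %), toluene, 70 °C
Reagents that add atoms: methyl methacrylate, C=C(C)C(=O)OC
Why: Cross metathesis of the only terminal alkene with a methacrylate should give the (E)-trisubstituted enoate C10=C11, the two trisubstituted alkenes being unreactive.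

**Step 8**
Reactants: 9 acetal enoate
Product: 10 methyl (2E,5S,6Z,9R,10E)-5,9-bis(tert-butyldimethylsilyloxy)-2,10-dimethyl-12-oxo-6-[(trimethylsilyl)methyl]dodeca-2,6,10-trienoate
Conditions: PPTS (cat.), acetone/H2O 10:1, rt
Reagents that add atoms: water, O
Why: Acid-catalysed hydrolysis of an allylic dimethyl acetal is fast under acid too weak to cleave secondary TBS ethers or to protodesilylate the allylsilane.

**Step 9**
Reactants: 10 enal enoate
Product: 11 methyl (2E,5S,6Z,9R,11E)-5,9,12-tris(tert-butyldimethylsilyloxy)-2-methyl-10-methylidene-6-[(trimethylsilyl)methyl]dodeca-2,6,11-trienoate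
Conditions: TBSOTf, Et3N, CH2Cl2, −78 to 0 °C
Reagents that add atoms: tert-butyldimethylsilyl triflate, CC(C)(C)[Si](C)(C)OS(=O)(=O)C(F)(F)F
Why: Soft enolisation (silyl dienol ether formation) silylates the aldehyde oxygen and removes a γ-proton from the unhindered C3 methyl group cis to the carbonyl, which creates C3=CH2 and the C1=C2 enol ether while the enoate is not enolised.

**Step 10**
Reactants: 11 silyl dienol ether/allylsilane/enoate
Product: 14 methyl (2S)-2-[(2R,3aR,4S,5R,7S,8aS)-2,4,7-tris(tert-butyldimethylsilyloxy)-3,8-dimethylidenedecahydroazulen-5-yl]propanoate, via monocyclic C1 radical 12 (not isolated), via bicyclic C11 radical 13 (not isolated)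
Conditions: 9,10-dicyanoanthracene (5 mol %), biphenyl (50 mol %), MeOH (10 equiv), 2,6-lutidine (0.5 equiv), MeCN/CH2Cl2 4:1 (0.005 M), 420 nm LED, Ar, 0 °C
Reagents that add atoms: none
Why: Proposed new method: photoexcited 9,10-dicyanoanthracene (hole relayed by biphenyl) takes one electron from the silyl dienol ether, the most easily oxidised π system of 11, the allylsilane carbon C6 attacks the umpoled C2, MeOH removes Me3Si+ to unveil the C7 methylene and the nucleophilic α-silyloxy radical 12, 12 adds to the enoate carbon C10, and the electrophilic α-ester radical 13 takes the electron back from the dicyanoanthracene radical anion and is protonated at C11, so the step is redox-neutral and contains no hydrogen-atom donor or oxidant that could intercept 12. The closest known reaction types are the anodic coupling of an enol ether radical cation with an allylsilane, the photoinduced-electron-transfer cyclisation of silyl enol ethers and the photoredox Giese addition with reductive radical-polar crossover; what is new is their merger, the α-oxy radical being trapped by carbon instead of being oxidised to the carbonyl level. Ring A closes 5-exo-trig (exo to both C1=C2 and C6=C7) and ring B closes 7-exo-trig onto C10=C11. C2 and C6 are set in an envelope transition state in which the C4 silyloxy group and the C7 branch are pseudo-equatorial and 1,3-cis and the silyloxyvinyl unit lies anti to the C7 branch, which gives the trans ring fusion. C1 follows from C2 because the new C1–C10 bond must be anti to C3 and the silyloxy group then takes the open sector between C3 and H2, C10 follows from C8 because allylic 1,3-strain with the new C7 methylene keeps H8 in the alkene plane and the silyloxy group pseudo-axial, which fixes the sign of the C6–C7–C8–C9 torsion and presents the enoate face that leaves C11 pseudo-equatorial, and C11 follows from C10 by protonation of the enolate anti to the C1 branch in the conformer with H10 in the enolate plane. The step needs site-selective oxidation (secured by the low oxidation potential of the dienol ether), attack at C2 and not at the diene terminus (that closure would be 5-endo), loss of silicon from carbon and not from oxygen (Me3Si next to a β-cation against a hindered O-TBS group) and no 1,5-hydrogen shift from C8 to C1 (polarity mismatch, H8 turned away).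

**Step 11**
Reactants: 14 bicyclic ester
Product: 15 (2S)-2-[(2R,3aR,4S,5R,7S,8aS)-2,4,7-tris(tert-butyldimethylsilyloxy)-3,8-dimethylidenedecahydroazulen-5-yl]propanal
Conditions: i-Bu2AlH (1.1 equiv), CH2Cl2, −78 °C; aq. potassium sodium tartrate; used directly
Reagents that add atoms: none
Why: Partial reduction of a methyl ester stops at the stable tetrahedral aluminium adduct at low temperature and releases the aldehyde on work-up without epimerising C11.

**Step 12**
Reactants: 15 aldehyde
Product: 16 (2S,3S)-2-[(2R,3aR,4S,5R,7S,8aS)-2,4,7-tris(tert-butyldimethylsilyloxy)-3,8-dimethylidenedecahydroazulen-5-yl]hex-5-en-3-ol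
Conditions: (−)-Ipc2B(allyl) (reagent derived from (+)-α-pinene), Et2O, −78 °C; then NaOH, H2O2, 0 °C
Reagents that add atoms: (−)-B-allyldiisopinocampheylborane, C=CCB([C@@H]1C[C@@H]2C[C@H]([C@H]1C)C2(C)C)[C@@H]1C[C@@H]2C[C@H]([C@H]1C)C2(C)C
Why: Brown asymmetric allylboration sets C12 as S, the reagent preference being matched with the Felkin–Anh preference of the α-methyl aldehyde.

**Step 13**
Reactants: 16 homoallylic alcohol
Product: 17 (2S,3S)-2-[(2R,3aR,4S,5R,7S,8aS)-2,4,7-tris(tert-butyldimethylsilyloxy)-3,8-dimethylidenedecahydroazulen-5-yl]hex-5-en-3-yl acetate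
Conditions: Ac2O, Et3N, DMAP (cat.), CH2Cl2, rt
Reagents that add atoms: acetic anhydride, CC(=O)OC(C)=O
Why: DMAP-catalysed acetylation meets only one free hydroxyl group, since C1, C4 and C8 carry silyl ethers.

**Step 14**
Reactants: 17 terminal alkene acetate
Product: 18 (2S,3S)-2-[(2R,3aR,4S,5R,7S,8aS)-2,4,7-tris(tert-butyldimethylsilyloxy)-3,8-dimethylidenedecahydroazulen-5-yl]-6-methylhept-5-en-3-yl acetate
Conditions: 2-methyl-2-butene/CH2Cl2 1:1, second-generation Grubbs catalyst (5 mol %), 40 °C
Reagents that add atoms: 2-methyl-2-butene, CC=C(C)C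
Why: Cross metathesis with 2-methyl-2-butene turns the monosubstituted alkene into the prenyl end, while the two hindered 1,1-disubstituted ring methylenes should not engage.

**Step 15**
Reactants: 18 tris-TBS ether
Product: 19 target, (2S,3S)-2-[(2R,3aR,4S,5R,7S,8aS)-2,4,7-trihydroxy-3,8-dimethylidenedecahydroazulen-5-yl]-6-methylhept-5-en-3-yl acetate
Conditions: HF·pyridine, pyridine, THF, 0 °C to rt
Reagents that add atoms: none
Why: Buffered fluoride-mediated desilylation cleaves all three TBS ethers under conditions too mild to hydrolyse or shift the acetate or to ionise the allylic alcohols.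

**Compound list**
1 | (E)-4,4-dimethoxy-2-methylbut-2-enal | COC(OC)/C=C(\C)C=O | starting material
2 | (2E,4R)-1,1-dimethoxy-3-methylhepta-2,6-dien-4-ol | COC(OC)/C=C(\C)[C@H](O)CC=C | intermediate
3 | TBS ether of 2 | COC(OC)/C=C(\C)[C@H](O[Si](C)(C)C(C)(C)C)CC=C | intermediate
4 | 2-[(trimethylsilyl)methyl]prop-2-en-1-ol | C=C(CO)C[Si](C)(C)C | starting material
5 | 2-[(trimethylsilyl)methyl]prop-2-enal | C=C(C=O)C[Si](C)(C)C | intermediate
6 | (2Z,5R,6E)-5-(TBSO)-8,8-dimethoxy-6-methyl-2-[(trimethylsilyl)methyl]octa-2,6-dienal | COC(OC)/C=C(\C)[C@H](O[Si](C)(C)C(C)(C)C)C/C=C(\C[Si](C)(C)C)C=O | intermediate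
7 | (4S,5Z,8R,9E)-8-(TBSO)-11,11-dimethoxy-9-methyl-5-[(trimethylsilyl)methyl]undeca-1,5,9-trien-4-ol | COC(OC)/C=C(\C)[C@H](O[Si](C)(C)C(C)(C)C)C/C=C(\C[Si](C)(C)C)[C@@H](O)CC=C | intermediate
8 | bis-TBS ether of the C4,C8 diol (terminal alkene) | COC(OC)/C=C(\C)[C@H](O[Si](C)(C)C(C)(C)C)C/C=C(\C[Si](C)(C)C)[C@@H](O[Si](C)(C)C(C)(C)C)CC=C | intermediate
9 | methyl (2E,5S,6Z,9R,10E)-5,9-bis(TBSO)-12,12-dimethoxy-2,10-dimethyl-6-[(trimethylsilyl)methyl]dodeca-2,6,10-trienoate | COC(OC)/C=C(\C)[C@H](O[Si](C)(C)C(C)(C)C)C/C=C(\C[Si](C)(C)C)[C@@H](O[Si](C)(C)C(C)(C)C)C/C=C(\C)C(=O)OC | intermediate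
10 | methyl (2E,5S,6Z,9R,10E)-5,9-bis(TBSO)-2,10-dimethyl-12-oxo-6-[(trimethylsilyl)methyl]dodeca-2,6,10-trienoate | O=C/C=C(\C)[C@H](O[Si](C)(C)C(C)(C)C)C/C=C(\C[Si](C)(C)C)[C@@H](O[Si](C)(C)C(C)(C)C)C/C=C(\C)C(=O)OC | intermediate
11 | methyl (2E,5S,6Z,9R,11E)-5,9,12-tris(TBSO)-2-methyl-10-methylidene-6-[(trimethylsilyl)methyl]dodeca-2,6,11-trienoate | CC(C)(C)[Si](C)(C)O/C=C/C(=C)[C@H](O[Si](C)(C)C(C)(C)C)C/C=C(\C[Si](C)(C)C)[C@@H](O[Si](C)(C)C(C)(C)C)C/C=C(\C)C(=O)OC | intermediate
12 | monocyclic C1 radical (ring A closed, C7 methylene formed, α-silyloxy radical at C1) | C=C1[C@H]([CH]O[Si](C)(C)C(C)(C)C)[C@@H](C(=C)[C@@H](O[Si](C)(C)C(C)(C)C)C/C=C(\C)C(=O)OC)C[C@H]1O[Si](C)(C)C(C)(C)C | intermediate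
13 | bicyclic C11 radical (rings A and B closed, α-ester radical at C11) | C=C1[C@@H]2[C@@H](O[Si](C)(C)C(C)(C)C)[C@@H]([C](C)C(=O)OC)C[C@H](O[Si](C)(C)C(C)(C)C)C(=C)[C@H]2C[C@H]1O[Si](C)(C)C(C)(C)C | intermediate
14 | methyl (2S)-2-[(2R,3aR,4S,5R,7S,8aS)-2,4,7-tris(TBSO)-3,8-dimethylidenedecahydroazulen-5-yl]propanoate | C=C1[C@@H]2[C@@H](O[Si](C)(C)C(C)(C)C)[C@@H]([C@H](C)C(=O)OC)C[C@H](O[Si](C)(C)C(C)(C)C)C(=C)[C@H]2C[C@H]1O[Si](C)(C)C(C)(C)C | intermediate
15 | (2S)-2-[tris(TBSO)-dimethylidenedecahydroazulen-5-yl]propanal | C=C1[C@@H]2[C@@H](O[Si](C)(C)C(C)(C)C)[C@@H]([C@H](C)C=O)C[C@H](O[Si](C)(C)C(C)(C)C)C(=C)[C@H]2C[C@H]1O[Si](C)(C)C(C)(C)C | intermediate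
16 | (2S,3S)-2-[tris(TBSO)-dimethylidenedecahydroazulen-5-yl]hex-5-en-3-ol | C=C1[C@@H]2[C@@H](O[Si](C)(C)C(C)(C)C)[C@@H]([C@H](C)[C@H](CC=C)O)C[C@H](O[Si](C)(C)C(C)(C)C)C(=C)[C@H]2C[C@H]1O[Si](C)(C)C(C)(C)C | intermediate
17 | acetate of 16 | C=C1[C@@H]2[C@@H](O[Si](C)(C)C(C)(C)C)[C@@H]([C@H](C)[C@H](CC=C)OC(C)=O)C[C@H](O[Si](C)(C)C(C)(C)C)C(=C)[C@H]2C[C@H]1O[Si](C)(C)C(C)(C)C | intermediate
18 | tris-TBS ether of the target | C=C1[C@@H]2[C@@H](O[Si](C)(C)C(C)(C)C)[C@@H]([C@H](C)[C@H](CC=C(C)C)OC(C)=O)C[C@H](O[Si](C)(C)C(C)(C)C)C(=C)[C@H]2C[C@H]1O[Si](C)(C)C(C)(C)C | intermediate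
19 | CNP0210891.2, (2S,3S)-2-[(2R,3aR,4S,5R,7S,8aS)-2,4,7-trihydroxy-3,8-dimethylidenedecahydroazulen-5-yl]-6-methylhept-5-en-3-yl acetate | C=C1[C@@H]2[C@@H](O)[C@@H]([C@H](C)[C@H](CC=C(C)C)OC(C)=O)C[C@H](O)C(=C)[C@H]2C[C@H]1O | target

**Step count and risk assessment**
Total step count: 15. Longest linear sequence: 14 (steps 1, 2 and 4 to 15).

Steps most likely to fail:

Step 10 (the labelled step). Three things may go wrong:
- The radical cation may lose its O-silyl group before the C2–C6 bond forms.
- The 7-exo addition may be too slow against unproductive decay of the α-silyloxy radical.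
- The facial selectivity at C4-controlled ring A closure or at C10 may be poor.

The fallback uses known chemistry and closes the rings in two separate operations; it sets out from 11 and returns at 15. Constant-current anodic oxidation of 11 (reticulated vitreous carbon anode, LiClO4, MeOH/CH2Cl2, 2,6-lutidine, mild acid work-up), an anodic enol ether/allylsilane olefin coupling, should give the trans-configured cyclopentanecarbaldehyde F1. SmI2/t-BuOH in THF then closes ring B by a 7-exo ketyl–olefin cyclisation, and the cis hydroxy ester lactonises to the tricyclic γ-lactone F2. AlMe3/MeNH(OMe)·HCl opens this to the hydroxy Weinreb amide F3, TBSOTf/2,6-lutidine gives the C1 silyl ether F4, and i-Bu2AlH delivers aldehyde 15.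

Step 4. The cross metathesis may stall because the hindered, electron-poor 1,1-disubstituted partner reacts more slowly than the terminal alkene homodimerises and the catalyst decays. The fallback replaces metathesis by carbonyl olefination; it sets out from 3 and returns at 6. Lemieux–Johnson cleavage of 3 (OsO4 cat., NaIO4, 2,6-lutidine, dioxane/H2O) at the only monosubstituted alkene should give the β-silyloxy aldehyde F5. A Wittig reaction with the stabilised ylide ethyl 2-(triphenylphosphoranylidene)-3-(trimethylsilyl)propanoate F6 (from Ph3P=CHCO2Et and ICH2SiMe3) gives the enoate F7 with the chain trans to the ester. i-Bu2AlH reduces it to the allylic alcohol F8, and MnO2 gives 6.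

Step 7. The second cross metathesis may give incomplete conversion, with homodimerisation next to the bulky C8 silyloxy group. The fallback builds the C8–C9 bond and the enoate at once; it sets out from 6, bypasses steps 5 to 7 and returns at 9. A vinylogous Mukaiyama aldol reaction couples enal 6 with the silyl ketene acetal of methyl tiglate F9 (methyl tiglate, LDA, TBSCl). It is promoted by the antipode of the N-tosyltryptophan-derived B-phenyloxazaborolidinone that leaves open the aldehyde face leading to 8S (i-PrOH, EtCN, −78 °C), and should give the δ-hydroxy enoate F10. TBSCl/imidazole then gives 9.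

**Further compounds**
F1 | step 10 | methyl (2E,5S)-5-(TBSO)-6-[(1S,2R,4R)-4-(TBSO)-2-formyl-3-methylidenecyclopentyl]-2-methylhepta-2,6-dienoate | C=C1[C@H](C=O)[C@@H](C(=C)[C@@H](O[Si](C)(C)C(C)(C)C)C/C=C(\C)C(=O)OC)C[C@H]1O[Si](C)(C)C(C)(C)C
F2 | step 10 | tricyclic cis-fused γ-lactone (O1–C12 closed, C4 and C8 OTBS) | C=C1[C@@H]2[C@@H](O3)[C@@H]([C@H](C)C3=O)C[C@H](O[Si](C)(C)C(C)(C)C)C(=C)[C@H]2C[C@H]1O[Si](C)(C)C(C)(C)C
F3 | step 10 | C1-hydroxy Weinreb amide | C=C1[C@@H]2[C@@H](O)[C@@H]([C@H](C)C(=O)N(C)OC)C[C@H](O[Si](C)(C)C(C)(C)C)C(=C)[C@H]2C[C@H]1O[Si](C)(C)C(C)(C)C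
F4 | step 10 | tris-TBS Weinreb amide | C=C1[C@@H]2[C@@H](O[Si](C)(C)C(C)(C)C)[C@@H]([C@H](C)C(=O)N(C)OC)C[C@H](O[Si](C)(C)C(C)(C)C)C(=C)[C@H]2C[C@H]1O[Si](C)(C)C(C)(C)C
F5 | step 4 | (3R,4E)-3-(TBSO)-6,6-dimethoxy-4-methylhex-4-enal | COC(OC)/C=C(\C)[C@H](O[Si](C)(C)C(C)(C)C)CC=O
F6 | step 4 | ethyl 2-(triphenylphosphoranylidene)-3-(trimethylsilyl)propanoate | CCOC(=O)C(C[Si](C)(C)C)=P(c1ccccc1)(c1ccccc1)c1ccccc1
F7 | step 4 | ethyl (2Z,5R,6E)-5-(TBSO)-8,8-dimethoxy-6-methyl-2-[(trimethylsilyl)methyl]octa-2,6-dienoate | COC(OC)/C=C(\C)[C@H](O[Si](C)(C)C(C)(C)C)C/C=C(\C[Si](C)(C)C)C(=O)OCC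
F8 | step 4 | (2Z,5R,6E)-5-(TBSO)-8,8-dimethoxy-6-methyl-2-[(trimethylsilyl)methyl]octa-2,6-dien-1-ol | COC(OC)/C=C(\C)[C@H](O[Si](C)(C)C(C)(C)C)C/C=C(\C[Si](C)(C)C)CO
F9 | step 7 | tert-butyl[(1-methoxy-2-methylbuta-1,3-dien-1-yl)oxy]dimethylsilane | COC(O[Si](C)(C)C(C)(C)C)=C(C)C=C
F10 | step 7 | methyl (2E,5S,6Z,9R,10E)-9-(TBSO)-5-hydroxy-12,12-dimethoxy-2,10-dimethyl-6-[(trimethylsilyl)methyl]dodeca-2,6,10-trienoate | COC(OC)/C=C(\C)[C@H](O[Si](C)(C)C(C)(C)C)C/C=C(\C[Si](C)(C)C)[C@@H](O)C/C=C(\C)C(=O)OC
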